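**Plan**

- Retrosynthesis: the quinone methide is traced to a triarylmethanol, whose two C7–aryl bonds are cut back to an ester. The C8≡C9–aryl unit is then cut by removing C9, leaving a diaryl ketone at C8. The C8–anisyl bond is cut to a phthalic anhydride, ring A is cut into a 2-aryl-5-methylfuran and maleic anhydride, and the furan–aryl bond is cut last.
- Ring A numbering: C1 (CH3), C2 (alkyne C8≡C9–aryl), C3 (C7), C4 (aryl), C5-H, C6-H. The enabling feature is that the C2 alkyne and the C3 triaryl carbon are ortho: without C9, C8 is an aroyl carbon and C7/C8 are the two carbonyl carbons of a 3-aryl-6-methylphthalic anhydride.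
- Forward order: furan–aryl bond; ring A (the only ring built) by cycloaddition and dehydration; anisyl onto C8; one-carbon insertion with aryl shift to the alkyne; ester; two aryl groups onto C7; demethylation with loss of water.
- Stereochemistry: the target has no stereogenic element. The only stereocentres of the route sit in racemic intermediates that are not isolated.

Key step: step 4

Remark on the chemistry: keto acid 8 is drawn open-chain; it may rest as its cyclic 3-hydroxyphthalide tautomer, which the base in step 4 opens. Compounds 7 and 9 are bought as solutions.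

**Step 1**
Reactants: 1 2-methylfuran; 2 4-bromoanisole
Product: 3 2-(4-methoxyphenyl)-5-methylfuran
Conditions: Pd(OAc)2 (2 mol%), PCy3·HBF4 (4 mol%), PivOH (30 mol%), K2CO3 (1.5 equiv), 1 (3 equiv), DMAc, 100 °C, sealed vessel
Reagents that add atoms: none
Why: Palladium-catalysed direct C–H arylation (concerted metalation–deprotonation assisted by pivalate) can only take place at C5, the one free α-position of the furan, so a single regioisomer is expected.

**Step 2**
Reactants: 3 2-(4-methoxyphenyl)-5-methylfuran; 4 maleic anhydride
Product: 6 3-(4-methoxyphenyl)-6-methylphthalic anhydride, via exo oxanorbornene anhydride adduct 5 (not isolated)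
Conditions: 4 (1.2 equiv), Et2O, rt; solvent removed; then MeSO3H, Ac2O, 0 °C → rt
Reagents that add atoms: none
Why: Diels–Alder cycloaddition of the 2,5-disubstituted furan gives the oxanorbornene, whose oxygen bridge should open under acid at the anisyl-stabilised bridgehead and lose water to the arene (dehydrative aromatisation), with Ac2O taking up the water and keeping the anhydride closed so that cycloreversion is outrun.

**Step 3**
Reactants: 6 3-(4-methoxyphenyl)-6-methylphthalic anhydride; 7 4-methoxyphenylmagnesium bromide
Product: 8 2-(4-methoxybenzoyl)-6-(4-methoxyphenyl)-3-methylbenzoic acid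
Conditions: 7 (1.05 equiv, slow addition), THF, −78 → 0 °C; then 1 M HCl
Reagents that add atoms: none
Why: Mono-addition of an aryl Grignard reagent to a cyclic anhydride stops at the magnesium keto carboxylate at low temperature, and attack is expected at the carbonyl beside the methyl group (C8) because the twisted anisyl ring screens both faces of its neighbouring carbonyl (C7), any regioisomeric keto acid being removed by crystallisation or chromatography.

**Step 4**
Reactants: 8 2-(4-methoxybenzoyl)-6-(4-methoxyphenyl)-3-methylbenzoic acid; 9 trimethylsilyldiazomethane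
Product: 15 2-[(4-methoxyphenyl)ethynyl]-6-(4-methoxyphenyl)-3-methylbenzoic acid, via lithium keto carboxylate 10 (not isolated), via lithiated silyldiazomethane 11 (not isolated), via diazo alkoxide 12 (not isolated), via diazoalkene 13 (not isolated), via alkylidene carbene 14 (not isolated)
Conditions: LiN(SiMe3)2 (1.0 equiv), THF, −78 °C; then Me3SiC(Li)N2 (from 9 and n-BuLi, 1.5 equiv), THF, −78 °C → rt; cold 0.5 M HCl to pH 3
Reagents that add atoms: none
Why: Colvin rearrangement: base turns 8 (including any cyclic hydroxyphthalide tautomer) into the open carboxylate 10, the small linear anion 11 adds to the C8 ketone to give alkoxide 12, Peterson-type loss of Me3SiOLi gives diazoalkene 13, N2 leaves, and in carbene 14 a 1,2-aryl shift from C8 to C9 creates the C8≡C9 triple bond and the C9–aryl bond. The closest known reaction type is the one-carbon conversion of diaryl ketones into diarylalkynes with lithiated trimethylsilyldiazomethane or with diazomethylphosphonate anions (Seyferth–Gilbert variant). No ring is closed and no stereocentre is created, the single stereocentre of racemic 12 being erased in the elimination. The step must tell the two former anhydride carbons apart: C7 is held as a carboxylate anion, which accepts no nucleophile and cannot lactonise with the C8 alkoxide, so only C8 reacts. Either aryl group on C8 can migrate with the same result, so no migratory preference has to be enforced, and the aryl shift of a diarylalkylidene carbene is expected to outrun capture by the carboxylate oxygen or insertion into a C–H bond of the C1 methyl group. The crowded C2–C8 bond already exists (it was an anhydride ring bond), so no coupling at C2 is required, and the cold, weakly acidic work-up guards the 2-alkynylbenzoic acid against lactonisation.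

**Step 5**
Reactants: 15 2-[(4-methoxyphenyl)ethynyl]-6-(4-methoxyphenyl)-3-methylbenzoic acid; 9 trimethylsilyldiazomethane
Product: 16 methyl 2-[(4-methoxyphenyl)ethynyl]-6-(4-methoxyphenyl)-3-methylbenzoate
Conditions: 9 (1.5 equiv), toluene/MeOH 4:1, 0 °C → rt; crude 15 used at once
Reagents that add atoms: none
Why: Esterification with the diazomethane equivalent in methanol is an O-alkylation of the carboxylate (proton transfer, then SN2 on the methyldiazonium ion), so the two ortho substituents do not hinder it and the acid, base or heat that would lactonise the alkynyl acid are avoided.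

**Step 6**
Reactants: 16 methyl 2-[(4-methoxyphenyl)ethynyl]-6-(4-methoxyphenyl)-3-methylbenzoate; 2 4-bromoanisole
Product: 19 bis(4-methoxyphenyl){2-[(4-methoxyphenyl)ethynyl]-6-(4-methoxyphenyl)-3-methylphenyl}methanol, via 4-methoxyphenyllithium 17 (not isolated), via diaryl ketone 18 (not isolated)
Conditions: 2 (4.2 equiv), n-BuLi (4.0 equiv), THF, −78 °C; then 16, −78 °C → rt; then H2O
Reagents that add atoms: none
Why: Bromine–lithium exchange on 2 gives 17, which adds twice to the ester (through ketone 18, more electrophilic than the ester) to give the tertiary alkoxide, the standard aryllithium route from a benzoate to a triarylmethanol, and the internal diarylalkyne should not react with an aryllithium at these temperatures.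

**Step 7**
Reactants: 19 bis(4-methoxyphenyl){2-[(4-methoxyphenyl)ethynyl]-6-(4-methoxyphenyl)-3-methylphenyl}methanol
Product: 21 selaginellin U, via triarylcarbenium bromide 20 (not isolated)
Conditions: BBr3 (10 equiv), CH2Cl2, −78 → 0 °C; then ice-water
Reagents that add atoms: none
Why: BBr3 cleaves the four aryl methyl ethers and ionises the triarylmethanol, and on hydrolysis the doubly para-hydroxylated trityl cation 20 loses a phenolic proton to give the quinone methide (fuchsone formation), while the ortho carbon of the C4 aryl ring, meta to its oxygen, is too poorly activated for Friedel–Crafts closure to a fluorene at low temperature.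

**Compound list**

1 | 2-methylfuran | Cc1ccco1 | starting material
2 | 4-bromoanisole (1-bromo-4-methoxybenzene) | COc1ccc(Br)cc1 | starting material
3 | 2-(4-methoxyphenyl)-5-methylfuran | Cc1ccc(-c2ccc(OC)cc2)o1 | intermediate
4 | maleic anhydride | O=C1C=CC(=O)O1 | starting material
5 | 1-(4-methoxyphenyl)-4-methyl-7-oxabicyclo[2.2.1]hept-5-ene-2,3-dicarboxylic anhydride, exo adduct (anhydride ring syn to the oxygen bridge), racemic, one enantiomer drawn, formed in situ | C[C@]12C=C[C@](c3ccc(OC)cc3)(O1)[C@@H]1C(=O)OC(=O)[C@@H]12 | intermediate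
6 | 3-(4-methoxyphenyl)-6-methylphthalic anhydride (4-(4-methoxyphenyl)-7-methyl-2-benzofuran-1,3-dione) | Cc1ccc(-c2ccc(OC)cc2)c2C(=O)OC(=O)c12 | intermediate
7 | 4-methoxyphenylmagnesium bromide (THF solution) | COc1ccc([Mg]Br)cc1 | starting material
8 | 2-(4-methoxybenzoyl)-6-(4-methoxyphenyl)-3-methylbenzoic acid | Cc1ccc(-c2ccc(OC)cc2)c(C(=O)O)c1C(=O)c1ccc(OC)cc1 | intermediate
9 | trimethylsilyldiazomethane | C[Si](C)(C)C=[N+]=[N-] | starting material
10 | lithium 2-(4-methoxybenzoyl)-6-(4-methoxyphenyl)-3-methylbenzoate, formed in situ | Cc1ccc(-c2ccc(OC)cc2)c(C(=O)[O-])c1C(=O)c1ccc(OC)cc1.[Li+] | intermediate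
11 | lithio(trimethylsilyl)diazomethane, formed in situ | [Li]C(=[N+]=[N-])[Si](C)(C)C | intermediate
12 | dilithium salt of 2-[2-diazo-1-hydroxy-1-(4-methoxyphenyl)-2-(trimethylsilyl)ethyl]-6-(4-methoxyphenyl)-3-methylbenzoic acid, racemic, formed in situ | Cc1ccc(-c2ccc(OC)cc2)c(C(=O)[O-])c1C([O-])(C(=[N+]=[N-])[Si](C)(C)C)c1ccc(OC)cc1.[Li+].[Li+] | intermediate
13 | lithium 2-[2-diazo-1-(4-methoxyphenyl)ethenyl]-6-(4-methoxyphenyl)-3-methylbenzoate, formed in situ | Cc1ccc(-c2ccc(OC)cc2)c(C(=O)[O-])c1C(=C=[N+]=[N-])c1ccc(OC)cc1.[Li+] | intermediate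
14 | alkylidene carbene: lithium 6-(4-methoxyphenyl)-3-methylbenzoate carrying at C2 a 1-(4-methoxyphenyl)ethenylidene unit with a carbene terminal carbon (C9), formed in situ | Cc1ccc(-c2ccc(OC)cc2)c(C(=O)[O-])c1C(=[C])c1ccc(OC)cc1.[Li+] | intermediate
15 | 2-[(4-methoxyphenyl)ethynyl]-6-(4-methoxyphenyl)-3-methylbenzoic acid | Cc1ccc(-c2ccc(OC)cc2)c(C(=O)O)c1C#Cc1ccc(OC)cc1 | intermediate
16 | methyl 2-[(4-methoxyphenyl)ethynyl]-6-(4-methoxyphenyl)-3-methylbenzoate | Cc1ccc(-c2ccc(OC)cc2)c(C(=O)OC)c1C#Cc1ccc(OC)cc1 | intermediate
17 | 4-methoxyphenyllithium, formed in situ | [Li]c1ccc(OC)cc1 | intermediate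
18 | {2-[(4-methoxyphenyl)ethynyl]-6-(4-methoxyphenyl)-3-methylphenyl}(4-methoxyphenyl)methanone, formed in situ | Cc1ccc(-c2ccc(OC)cc2)c(C(=O)c2ccc(OC)cc2)c1C#Cc1ccc(OC)cc1 | intermediate
19 | bis(4-methoxyphenyl){2-[(4-methoxyphenyl)ethynyl]-6-(4-methoxyphenyl)-3-methylphenyl}methanol | Cc1ccc(-c2ccc(OC)cc2)c(C(O)(c2ccc(OC)cc2)c2ccc(OC)cc2)c1C#Cc1ccc(OC)cc1 | intermediate
20 | bis(4-hydroxyphenyl){2-[(4-hydroxyphenyl)ethynyl]-6-(4-hydroxyphenyl)-3-methylphenyl}methylium bromide (the O-protonated target), formed in situ | Cc1ccc(-c2ccc(O)cc2)c([C+](c2ccc(O)cc2)c2ccc(O)cc2)c1C#Cc1ccc(O)cc1.[Br-] | intermediate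
21 | selaginellin U, 4-{(4-hydroxyphenyl){2-[(4-hydroxyphenyl)ethynyl]-6-(4-hydroxyphenyl)-3-methylphenyl}methylidene}cyclohexa-2,5-dien-1-one | Cc1ccc(-c2ccc(O)cc2)c(C(=C2C=CC(=O)C=C2)c2ccc(O)cc2)c1C#Cc1ccc(O)cc1 | target

**Count and risks**

Total step count: 7. Longest linear sequence: 7 steps (1 to 21); 2, 4, 7 and 9 enter as bought materials.

Steps most likely to fail:

1. Step 4. The diazomethyl anion may add too slowly to the doubly ortho-flanked ketone. The free carbene may also be diverted before the aryl shift (capture by the neighbouring carboxylate oxygen, insertion into a C–H bond of the C1 methyl group), or the alkynyl acid may lactonise on acidification. The fallback sets out from 8 and returns at 15, and replaces the free carbene by a carbenoid. Compound 8, as its lithium salt, is olefinated with diethyl [dichloro(lithio)methyl]phosphonate (from diethyl (dichloromethyl)phosphonate and LiN(iPr)2, THF, −78 °C → rt; Horner–Wadsworth–Emmons-type reaction). This gives 2-[2,2-dichloro-1-(4-methoxyphenyl)ethenyl]-6-(4-methoxyphenyl)-3-methylbenzoic acid F1. n-BuLi (3 equiv, THF, −78 → 0 °C) then effects chlorine–lithium exchange and Fritsch–Buttenberg–Wiechell rearrangement, in which the aryl shift is concerted with loss of chloride, and gives 15 after the same cold work-up.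

2. Step 3. The Grignard reagent may attack the carbonyl beside the anisyl ring (poor regioselectivity between two flanked carbonyls), or add a second time to give a 3,3-diarylphthalide. The fallback sets out from 4-bromoanisole 2, bypasses 3 to 6 and returns at 8; the position of the ketone is fixed by a halogen. Purchased 2-bromo-3-methylbenzoic acid undergoes bromine–lithium exchange (n-BuLi, 2.1 equiv, THF, −100 °C) and acylation with purchased 4-methoxy-N-methoxy-N-methylbenzamide to give 2-(4-methoxybenzoyl)-3-methylbenzoic acid F2. Carboxylate-directed ortho C–H arylation of F2 with 2 ([RuCl2(p-cymene)]2, PEt3·HBF4, K2CO3, NMP, 100 °C) can only occur at the single free position ortho to the carboxyl group and gives 8.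

3. Step 2. Cycloreversion of the furan adduct and acid-induced decomposition of the electron-rich aryl furan (or acetylation of the anisyl ring) may compete with dehydration. The fallback sets out from 3 and returns at 6, and avoids strong acid. Cycloaddition of 3 with dimethyl acetylenedicarboxylate (toluene, 90 °C) gives the stable dimethyl 1-(4-methoxyphenyl)-4-methyl-7-oxabicyclo[2.2.1]hepta-2,5-diene-2,3-dicarboxylate F3 (racemic). Reductive removal of the oxygen bridge with low-valent titanium (TiCl4/LiAlH4/Et3N, THF, reflux) gives dimethyl 3-(4-methoxyphenyl)-6-methylphthalate F4. Saponification (KOH, aqueous ethylene glycol, 120 °C; then HCl) gives 3-(4-methoxyphenyl)-6-methylphthalic acid F5, which Ac2O at reflux closes to 6.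

**Further compounds**

F1 | step 4 | 2-[2,2-dichloro-1-(4-methoxyphenyl)ethenyl]-6-(4-methoxyphenyl)-3-methylbenzoic acid | Cc1ccc(-c2ccc(OC)cc2)c(C(=O)O)c1C(=C(Cl)Cl)c1ccc(OC)cc1
F2 | step 3 | 2-(4-methoxybenzoyl)-3-methylbenzoic acid | Cc1cccc(C(=O)O)c1C(=O)c1ccc(OC)cc1
F3 | step 2 | dimethyl 1-(4-methoxyphenyl)-4-methyl-7-oxabicyclo[2.2.1]hepta-2,5-diene-2,3-dicarboxylate (racemic, one enantiomer drawn) | C[C@]12C=C[C@](c3ccc(OC)cc3)(O1)C(C(=O)OC)=C2C(=O)OC
F4 | step 2 | dimethyl 3-(4-methoxyphenyl)-6-methylphthalate | Cc1ccc(-c2ccc(OC)cc2)c(C(=O)OC)c1C(=O)OC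
F5 | step 2 | 3-(4-methoxyphenyl)-6-methylphthalic acid | Cc1ccc(-c2ccc(OC)cc2)c(C(=O)O)c1C(=O)O
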